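**Retrosynthetic overview**

1. The target is cut at the C5′–C6′ single bond of the diene (Stille coupling) into alkenyl iodide 15, which carries the butenolide, and alkenylstannane 28, which carries both furans; the two furan rings are bought (3-bromofuran, 4-bromofuran-2-carbaldehyde).
2. The strategy rests on the γ-alkylidene butenolide being an enol lactone (ring O1–C2(=O)–C3(Me)=C4–C5, exocyclic C5=C1′ with the chain cis to C4). Its E geometry is stored as the unlike relative configuration of two C–O stereocentres, C5–O1 and C1′–OH, and released by anti-elimination.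
3. That C5/C1′ pair comes from a trans-epoxide: the carbonyl oxygen of a Z-enoate opens the allylic epoxide carbon with inversion and closes the butenolide through O1–C5. This is the only ring made in the route.
4. Epoxy enoate 9 is made from (R)-citronellol, which supplies the C2′ methyl centre, by silylation, ozonolysis, aldehyde dehydrogenation, Still–Gennari olefination and epoxidation of the distal E-alkene.
5. Stannane 28 is made by furyllithium addition and deoxygenation (linking the furans), Negishi alkylation with a pentynylzinc reagent, hydrozirconation–iodination and iodine–lithium–tin exchange.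

Key step: step 6

Remark: the epoxide is introduced on the dienoate after the olefination, which avoids a labile epoxy aldehyde; the other trans-epoxide diastereomer would serve equally, since C5 and C1′ both become sp2 in step 7.

**Route**

Step 1
Reactants: 1 (R)-citronellol
Product: 2 tert-butyl{[(3R)-3,7-dimethyloct-6-en-1-yl]oxy}diphenylsilane
Conditions: TBDPSCl, imidazole, DMF, 0 °C → rt
Reagents that add atoms: tert-butyl(chloro)diphenylsilane, CC(C)(C)[Si](Cl)(c1ccccc1)c1ccccc1
Why: Imidazole-promoted silylation of the primary alcohol; the TBDPS ether should survive ozone, base, sulfonic acid and Tf2O, and its hindered oxygen is a poor internal nucleophile.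

Step 2
Reactants: 2 tert-butyl{[(3R)-3,7-dimethyloct-6-en-1-yl]oxy}diphenylsilane
Product: 4 (4R)-6-[(tert-butyldiphenylsilyl)oxy]-4-methylhexanal, via ozonide 3 (not isolated)
Conditions: O3, CH2Cl2, −78 °C; then PPh3, −78 °C → rt
Reagents that add atoms: ozone, [O-][O+]=O
Why: Ozonolysis (cycloaddition to the secondary ozonide, reductive cleavage by PPh3) cuts the only alkene to the aldehyde and acetone without touching the remote stereocentre.

Step 3
Reactants: 4 (4R)-6-[(tert-butyldiphenylsilyl)oxy]-4-methylhexanal
Product: 5 (2E,4S)-6-[(tert-butyldiphenylsilyl)oxy]-4-methylhex-2-enal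
Conditions: 2-iodoxybenzoic acid (IBX), 4-methoxypyridine N-oxide, DMSO, 25 °C
Reagents that add atoms: none
Why: IBX-mediated α,β-dehydrogenation of the aldehyde through its enol should give the conjugated E-enal, and the amine-oxide-activated reagent works at ambient temperature, which limits enolisation toward the γ-stereocentre (the descriptor changes from R to S only because the priorities change).

Step 4
Reactants: 5 (2E,4S)-6-[(tert-butyldiphenylsilyl)oxy]-4-methylhex-2-enal; 6 ethyl 2-[bis(2,2,2-trifluoroethoxy)phosphoryl]propanoate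
Product: 8 ethyl (2Z,4E,6S)-8-[(tert-butyldiphenylsilyl)oxy]-2,6-dimethylocta-2,4-dienoate, via potassium phosphonate carbanion 7 (not isolated)
Conditions: 6, KN(SiMe3)2, 18-crown-6, THF, −78 °C; then 5, −78 °C
Reagents that add atoms: none
Why: Still–Gennari olefination: the electron-poor trifluoroethyl phosphonate with a dissociated potassium counter-ion eliminates under kinetic control to the Z-trisubstituted enoate, leaving the E-alkene and C6 unchanged.

Step 5
Reactants: 8 ethyl (2Z,4E,6S)-8-[(tert-butyldiphenylsilyl)oxy]-2,6-dimethylocta-2,4-dienoate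
Product: 9 ethyl (2Z)-3-[(2R,3R)-3-{(2S)-4-[(tert-butyldiphenylsilyl)oxy]butan-2-yl}oxiran-2-yl]-2-methylprop-2-enoate
Conditions: 1,2:4,5-di-O-isopropylidene-β-D-erythro-2,3-hexodiulo-2,6-pyranose (fructose-derived Shi ketone, 30 mol%), KHSO5 (as 2KHSO5·KHSO4·K2SO4), K2CO3, Bu4NHSO4 (cat.), aq Na2B4O7 buffer, MeCN–CH2(OMe)2, 0 °C
Reagents that add atoms: potassium peroxymonosulfate, OOS(=O)(=O)[O-].[K+]
Why: Shi epoxidation: the electrophilic chiral dioxirane should attack only the distal, more electron-rich C4=C5 bond, syn-addition to the E-alkene gives the trans-epoxide stereospecifically, and by analogy with simple trans-alkenes this ketone is expected to give the (2R,3R) isomer.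

Step 6
Reactants: 9 ethyl (2Z)-3-[(2R,3R)-3-{(2S)-4-[(tert-butyldiphenylsilyl)oxy]butan-2-yl}oxiran-2-yl]-2-methylprop-2-enoate
Product: 10 (5S)-5-{(1R,2S)-4-[(tert-butyldiphenylsilyl)oxy]-1-hydroxy-2-methylbutyl}-3-methylfuran-2(5H)-one
Conditions: (+)-camphor-10-sulfonic acid (0.5 equiv), H2O (2 equiv), CH2Cl2, 0 °C → rt
Reagents that add atoms: water, O
Why: The sulfonic acid protonates the epoxide and the carbonyl oxygen of the Z-enoate, held next to the allylic epoxide carbon by the cis geometry, attacks that carbon (the future C5) from the rear in a 5-exo-tet closure that forms O1–C5 and the butenolide ring, after which water adds to the cyclic dialkoxycarbenium ion and ethanol is expelled. The closest known reaction type is the acid-mediated lactonisation of Z-configured γ,δ-epoxy enoates (and of γ,δ-epoxy esters generally) to γ-(α-hydroxyalkyl) lactones. C5 is set by SN2 inversion of the epoxide carbon and C1′ keeps the configuration of the second epoxide carbon, so the (2R,3R) trans-epoxide becomes the unlike 5S,1′R pair. The step needs the five-membered exo mode at the allylic carbon over 6-endo attack at the distal carbon, and it needs stereospecific inversion: the shorter tether and allylic activation favour 5-exo, while the electron-poor enoate disfavours an allylic cation and the non-nucleophilic acid at low temperature keeps the opening SN2-like. The hindered silyl ether oxygen is not expected to compete as an internal nucleophile, and the C2′ methyl centre is not touched.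

Step 7
Reactants: 10 (5S)-5-{(1R,2S)-4-[(tert-butyldiphenylsilyl)oxy]-1-hydroxy-2-methylbutyl}-3-methylfuran-2(5H)-one
Product: 12 (5E)-5-{(2S)-4-[(tert-butyldiphenylsilyl)oxy]-2-methylbutylidene}-3-methylfuran-2(5H)-one, via triflate 11 (not isolated)
Conditions: Tf2O, pyridine, CH2Cl2, −78 °C → rt
Reagents that add atoms: none
Why: Triflation followed by pyridine-induced anti-periplanar E2 elimination of C5–H and the C1′ triflate (stereospecific β-elimination of γ-(α-sulfonyloxyalkyl)butenolides) should turn the unlike 5S,1′R pair into the E-alkylidene with the chain cis to C4, the acidic C5–H directing the elimination away from C2′–H.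

Step 8
Reactants: 12 (5E)-5-{(2S)-4-[(tert-butyldiphenylsilyl)oxy]-2-methylbutylidene}-3-methylfuran-2(5H)-one
Product: 13 (5E)-5-[(2S)-4-hydroxy-2-methylbutylidene]-3-methylfuran-2(5H)-one
Conditions: HF·pyridine, pyridine, THF, 0 °C → rt
Reagents that add atoms: none
Why: Fluoride-mediated silyl ether cleavage under buffered, non-basic conditions should free the primary alcohol without opening the enol lactone or removing the acidic allylic C2′–H.

Step 9
Reactants: 13 (5E)-5-[(2S)-4-hydroxy-2-methylbutylidene]-3-methylfuran-2(5H)-one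
Product: 14 (3S)-3-methyl-4-[(2E)-4-methyl-5-oxofuran-2(5H)-ylidene]butanal
Conditions: Dess–Martin periodinane, CH2Cl2, 0 °C → rt
Reagents that add atoms: none
Why: Dess–Martin oxidation gives the aldehyde under near-neutral conditions without over-oxidation; the stereocentre is β to the new carbonyl and cannot epimerise by enolisation.

Step 10
Reactants: 14 (3S)-3-methyl-4-[(2E)-4-methyl-5-oxofuran-2(5H)-ylidene]butanal
Product: 15 (5E)-5-[(2S,4E)-5-iodo-2-methylpent-4-en-1-ylidene]-3-methylfuran-2(5H)-one
Conditions: CrCl2, CHI3, THF–1,4-dioxane, 0 °C → rt, dark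
Reagents that add atoms: iodoform, IC(I)I
Why: Takai iodo-olefination (addition of the geminal dichromium species from CHI3 and CrCl2 to the aldehyde, then elimination) should give the E-alkenyl iodide chemoselectively under non-basic conditions that spare the enol lactone and C2′.

Step 11
Reactants: 16 3-bromofuran; 17 4-bromofuran-2-carbaldehyde
Product: 19 (4-bromofuran-2-yl)(furan-3-yl)methanol (racemic), via furan-3-yllithium 18 (not isolated)
Conditions: 16, n-BuLi, THF, −78 °C; then 17, −78 °C; aq NH4Cl
Reagents that add atoms: none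
Why: Bromine–lithium exchange gives furan-3-yllithium, positionally stable at −78 °C, which undergoes 1,2-addition to the aldehyde faster than exchange with the ring bromide; the carbinol centre is removed in the next step.

Step 12
Reactants: 19 (4-bromofuran-2-yl)(furan-3-yl)methanol
Product: 20 4-bromo-2-(furan-3-ylmethyl)furan
Conditions: Et3SiH, CF3CO2H, CH2Cl2, −30 → 0 °C
Reagents that add atoms: none
Why: Ionic hydrogenation: acid ionisation to the doubly furyl-stabilised carbocation and hydride transfer from excess Et3SiH at low temperature should outrun Friedel–Crafts oligomerisation of the furans.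

Step 13
Reactants: 21 pent-3-yn-1-ol
Product: 22 5-iodopent-2-yne
Conditions: I2, PPh3, imidazole, CH2Cl2, 0 °C → rt
Reagents that add atoms: iodine, II
Why: Appel-type iodination, SN2 displacement of the alkoxyphosphonium ion by iodide at a primary carbon.

Step 14
Reactants: 20 4-bromo-2-(furan-3-ylmethyl)furan; 22 5-iodopent-2-yne
Product: 24 2-(furan-3-ylmethyl)-4-(pent-3-yn-1-yl)furan, via pent-3-yn-1-ylzinc iodide 23 (not isolated)
Conditions: 22, Zn, LiCl, THF, 40 °C; then 20, Pd(OAc)2 (2 mol%), 2-dicyclohexylphosphino-2′,6′-dimethoxybiphenyl (SPhos, 4 mol%), THF, rt → 50 °C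
Reagents that add atoms: none
Why: Negishi cross-coupling: zinc insertion gives a tolerant primary alkylzinc that couples with the β-bromofuran by oxidative addition, transmetalation and reductive elimination, the remote internal alkyne staying inert.

Step 15
Reactants: 24 2-(furan-3-ylmethyl)-4-(pent-3-yn-1-yl)furan
Product: 26 2-(furan-3-ylmethyl)-4-[(3E)-4-iodopent-3-en-1-yl]furan, via alkenylzirconocene chloride 25 (not isolated)
Conditions: Cp2Zr(H)Cl (3 equiv), THF, 50 °C; then I2, 0 °C
Reagents that add atoms: iodine, II
Why: Hydrozirconation–iodination: syn-addition of Zr–H, equilibration by excess reagent and warming to place zirconium on the less hindered methyl-bearing carbon, and iodinolysis of C–Zr with retention should give the (E)-2-iodoalk-2-ene.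

Step 16
Reactants: 26 2-(furan-3-ylmethyl)-4-[(3E)-4-iodopent-3-en-1-yl]furan
Product: 28 tributyl{(2E)-5-[5-(furan-3-ylmethyl)furan-3-yl]pent-2-en-2-yl}stannane, via alkenyllithium 27 (not isolated)
Conditions: t-BuLi (2 equiv), Et2O, −78 °C; then Bu3SnCl, −78 °C → rt
Reagents that add atoms: tributyltin chloride, CCCC[Sn](Cl)(CCCC)CCCC
Why: Iodine–lithium exchange at −78 °C is faster than furan deprotonation and retains the alkene geometry, and the alkenyllithium is trapped at tin by transmetalation.

Step 17
Reactants: 15 (5E)-5-[(2S,4E)-5-iodo-2-methylpent-4-en-1-ylidene]-3-methylfuran-2(5H)-one; 28 tributyl{(2E)-5-[5-(furan-3-ylmethyl)furan-3-yl]pent-2-en-2-yl}stannane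
Product: 29 (5E)-5-{(2S,4E,6E)-9-[5-(furan-3-ylmethyl)furan-3-yl]-2,6-dimethylnona-4,6-dien-1-ylidene}-3-methylfuran-2(5H)-one
Conditions: Pd(PPh3)4 (10 mol%), copper thiophene-2-carboxylate Cu(O2CC4H3S), Ph2P(O)ONBu4, DMF, rt, dark
Reagents that add atoms: none
Why: Copper-assisted, fluoride-free Stille coupling (oxidative addition of the alkenyl iodide to zerovalent palladium, tin-to-copper-to-palladium transmetalation driven by the phosphinate tin scavenger, reductive elimination) should join the two alkenes with retention of both geometries under neutral conditions that the E-alkylidene lactone and the furans tolerate.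

**Compound list**

1 | (R)-citronellol | C[C@H](CCC=C(C)C)CCO | starting material
2 | tert-butyl{[(3R)-3,7-dimethyloct-6-en-1-yl]oxy}diphenylsilane | C[C@H](CCC=C(C)C)CCO[Si](c1ccccc1)(c1ccccc1)C(C)(C)C | intermediate
3 | 5-{(3R)-5-[(tert-butyldiphenylsilyl)oxy]-3-methylpentyl}-3,3-dimethyl-1,2,4-trioxolane (ozonide, both epimers at the ring carbon) | C[C@H](CCC1OOC(C)(C)O1)CCO[Si](c1ccccc1)(c1ccccc1)C(C)(C)C | intermediate
4 | (4R)-6-[(tert-butyldiphenylsilyl)oxy]-4-methylhexanal | C[C@H](CCC=O)CCO[Si](c1ccccc1)(c1ccccc1)C(C)(C)C | intermediate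
5 | (2E,4S)-6-[(tert-butyldiphenylsilyl)oxy]-4-methylhex-2-enal | C[C@H](/C=C/C=O)CCO[Si](c1ccccc1)(c1ccccc1)C(C)(C)C | intermediate
6 | ethyl 2-[bis(2,2,2-trifluoroethoxy)phosphoryl]propanoate | CCOC(=O)C(C)P(=O)(OCC(F)(F)F)OCC(F)(F)F | starting material
7 | potassium salt of the α-carbanion of 6 | CCOC(=O)[C-](C)P(=O)(OCC(F)(F)F)OCC(F)(F)F.[K+] | intermediate
8 | ethyl (2Z,4E,6S)-8-[(tert-butyldiphenylsilyl)oxy]-2,6-dimethylocta-2,4-dienoate | CCOC(=O)/C(C)=C\C=C\[C@@H](C)CCO[Si](c1ccccc1)(c1ccccc1)C(C)(C)C | intermediate
9 | ethyl (2Z)-3-[(2R,3R)-3-{(2S)-4-[(tert-butyldiphenylsilyl)oxy]butan-2-yl}oxiran-2-yl]-2-methylprop-2-enoate | CCOC(=O)/C(C)=C\[C@H]1O[C@@H]1[C@@H](C)CCO[Si](c1ccccc1)(c1ccccc1)C(C)(C)C | intermediate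
10 | (5S)-5-{(1R,2S)-4-[(tert-butyldiphenylsilyl)oxy]-1-hydroxy-2-methylbutyl}-3-methylfuran-2(5H)-one | CC1=C[C@@H]([C@H](O)[C@@H](C)CCO[Si](c2ccccc2)(c2ccccc2)C(C)(C)C)OC1=O | intermediate
11 | (1R,2S)-4-[(tert-butyldiphenylsilyl)oxy]-2-methyl-1-[(2S)-4-methyl-5-oxo-2,5-dihydrofuran-2-yl]butyl trifluoromethanesulfonate | CC1=C[C@@H]([C@H](OS(=O)(=O)C(F)(F)F)[C@@H](C)CCO[Si](c2ccccc2)(c2ccccc2)C(C)(C)C)OC1=O | intermediate
12 | (5E)-5-{(2S)-4-[(tert-butyldiphenylsilyl)oxy]-2-methylbutylidene}-3-methylfuran-2(5H)-one | CC1=C/C(=C\[C@@H](C)CCO[Si](c2ccccc2)(c2ccccc2)C(C)(C)C)OC1=O | intermediate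
13 | (5E)-5-[(2S)-4-hydroxy-2-methylbutylidene]-3-methylfuran-2(5H)-one | CC1=C/C(=C\[C@@H](C)CCO)OC1=O | intermediate
14 | (3S)-3-methyl-4-[(2E)-4-methyl-5-oxofuran-2(5H)-ylidene]butanal | CC1=C/C(=C\[C@@H](C)CC=O)OC1=O | intermediate
15 | (5E)-5-[(2S,4E)-5-iodo-2-methylpent-4-en-1-ylidene]-3-methylfuran-2(5H)-one | CC1=C/C(=C\[C@@H](C)C/C=C/I)OC1=O | intermediate
16 | 3-bromofuran | Brc1ccoc1 | starting material
17 | 4-bromofuran-2-carbaldehyde | O=Cc1cc(Br)co1 | starting material
18 | furan-3-yllithium | [Li]c1ccoc1 | intermediate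
19 | (4-bromofuran-2-yl)(furan-3-yl)methanol (racemic) | OC(c1cc(Br)co1)c1ccoc1 | intermediate
20 | 4-bromo-2-(furan-3-ylmethyl)furan | Brc1coc(Cc2ccoc2)c1 | intermediate
21 | pent-3-yn-1-ol | CC#CCCO | starting material
22 | 5-iodopent-2-yne | CC#CCCI | intermediate
23 | pent-3-yn-1-ylzinc iodide | CC#CCC[Zn]I | intermediate
24 | 2-(furan-3-ylmethyl)-4-(pent-3-yn-1-yl)furan | CC#CCCc1coc(Cc2ccoc2)c1 | intermediate
25 | chlorobis(cyclopentadienyl){(2E)-5-[5-(furan-3-ylmethyl)furan-3-yl]pent-2-en-2-yl}zirconium (Zr trans to the chain) | C/C(=C\CCc1coc(Cc2ccoc2)c1)[Zr](Cl)(C1C=CC=C1)C1C=CC=C1 | intermediate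
26 | 2-(furan-3-ylmethyl)-4-[(3E)-4-iodopent-3-en-1-yl]furan | C/C(I)=C\CCc1coc(Cc2ccoc2)c1 | intermediate
27 | {(2Z)-5-[5-(furan-3-ylmethyl)furan-3-yl]pent-2-en-2-yl}lithium (Li trans to the chain, same geometry as 26; the descriptor changes because Li ranks below CH3) | C/C([Li])=C\CCc1coc(Cc2ccoc2)c1 | intermediate
28 | tributyl{(2E)-5-[5-(furan-3-ylmethyl)furan-3-yl]pent-2-en-2-yl}stannane | C/C(=C\CCc1coc(Cc2ccoc2)c1)[Sn](CCCC)(CCCC)CCCC | intermediate
29 | (5E)-5-{(2S,4E,6E)-9-[5-(furan-3-ylmethyl)furan-3-yl]-2,6-dimethylnona-4,6-dien-1-ylidene}-3-methylfuran-2(5H)-one | CC1=C/C(=C\[C@@H](C)C/C=C/C(C)=C/CCc2coc(Cc3ccoc3)c2)OC1=O | target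

**Step count and risks**

Total steps: 17. Longest linear sequence: 11 steps (steps 1–10 and 17, from (R)-citronellol); the stannane branch is steps 11–16.

The three steps most likely to fail:

1. The anti-elimination (step 7). Deprotonation at C5 ahead of C–O cleavage (an E1cB course through the aromatic 2-oxidofuran), or re-addition and re-elimination promoted by the pyridinium salt, would uncouple the alkene geometry from the C5/C1′ configuration and let the product drift toward the more stable Z-alkylidene. As a fallback, 10 would be dehydrated in a Mitsunobu-type redox process (PPh3, diisopropyl azodicarboxylate, THF, 0 °C → rt). The alkoxyphosphonium ion formed at O1′ leaves in a concerted anti-elimination under essentially neutral conditions, with no sulfonate and no free amine, and the sequence returns directly to 12. No new isolable compound is made (listed as F0).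

2. The epoxide-opening lactonisation (step 6). The ethyl ester carbonyl may be too weak a nucleophile, so that ionisation of the epoxide, 6-endo attack at the distal carbon, capture by the silyl ether oxygen or stalling before loss of the ethyl group competes with the 5-exo closure. As a fallback, 9 would be saponified (LiOH, THF–H2O, 0 °C → rt) to (2Z)-3-[(2R,3R)-3-{(2S)-4-[(tert-butyldiphenylsilyl)oxy]butan-2-yl}oxiran-2-yl]-2-methylprop-2-enoic acid F1. On buffered acidification (NaH2PO4, then catalytic pyridinium p-toluenesulfonate in CH2Cl2 if needed) the carboxyl group, a far better internal nucleophile that needs no dealkylation and no strong acid, should open the epoxide at the allylic carbon with the same inversion and return to 10.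

3. The final Stille coupling (step 17). Transmetalation from the α-methyl-substituted alkenylstannane may be slow enough that homocoupling of 15, protodestannylation of 28 or geometric drift of the alkylidene lactone takes over. As a fallback the polarity of the coupling would be reversed. Aldehyde 14 would be converted by a Takai-type chromium-mediated stannyl-olefination (CrCl2, Bu3SnCHBr2, LiI, THF–DMF, rt) into the unhindered alkenylstannane (5E)-3-methyl-5-[(2S,4E)-2-methyl-5-(tributylstannyl)pent-4-en-1-ylidene]furan-2(5H)-one F2. This would be coupled with alkenyl iodide 26 (Pd2(dba)3, AsPh3, N-methylpyrrolidone, rt) to return at 29; steps 10 and 16 would then not be needed.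

**Further compounds**

F0 | step 7 | none | none
F1 | step 6 | (2Z)-3-[(2R,3R)-3-{(2S)-4-[(tert-butyldiphenylsilyl)oxy]butan-2-yl}oxiran-2-yl]-2-methylprop-2-enoic acid | OC(=O)/C(C)=C\[C@H]1O[C@@H]1[C@@H](C)CCO[Si](c1ccccc1)(c1ccccc1)C(C)(C)C
F2 | step 17 | (5E)-3-methyl-5-[(2S,4E)-2-methyl-5-(tributylstannyl)pent-4-en-1-ylidene]furan-2(5H)-one | CC1=C/C(=C\[C@@H](C)C/C=C/[Sn](CCCC)(CCCC)CCCC)OC1=O
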